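Ring B of the aryltetralin is closed last through its C4–C4a bond. The step exploits that C4a of ring A lies para to the free C7 hydroxyl, while the pendant trimethoxyphenyl ring carries no phenol: once the catechol is unmasked, the C7 phenoxide makes C4a the only carbon nucleophile in reach of an open-chain α-substituted acrylate whose CH2 terminus becomes C4. One 6-endo conjugate addition forms the carbocycle and, under equilibrating base, sets C3 trans to C2. The precursor is acyclic; C1 stems from a rhodium-catalysed asymmetric arylation of a coumarin whose ring oxygen is the later C8 hydroxyl, C2 from trans alkylation of that lactone.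

Key step: step 7

Remark: 8-hydroxy-7-methoxycoumarin is taken as a commercial starting material, and the ligand enantiomer in step 2 is assumed to be the one that gives 4S. Atom labels follow the tetralin of the target: C1 carries the aryl group, C2 and C3 the hydroxymethyl carbons C2a and C3a, C4 is the ring CH2, C4a/C8a are the fusion carbons, C6 carries OMe, C7 and C8 the hydroxyls.

Step 1
Reactants: 1 8-hydroxy-7-methoxycoumarin
Product: 2 8-[(tert-butyldimethylsilyl)oxy]-7-methoxycoumarin
Conditions: TBSCl, imidazole, DMF, 25 °C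
Reagents that add atoms: tert-butyldimethylsilyl chloride (TBSCl), C[Si](C)(Cl)C(C)(C)C
Why: Standard silylation masks the later C7 hydroxyl as an aryl silyl ether that should survive the enolate steps and is removed by fluoride in the key step.

Step 2
Reactants: 2 silylated coumarin; 3 3,4,5-trimethoxyphenylboronic acid
Product: 4 (4S)-8-[(tert-butyldimethylsilyl)oxy]-7-methoxy-4-(3,4,5-trimethoxyphenyl)-3,4-dihydro-2H-chromen-2-one
Conditions: Rh(acac)(C2H4)2 (3 mol %), (S)-SEGPHOS (3.3 mol %), 3 (5 equiv), dioxane/H2O 10:1, 60 °C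
Reagents that add atoms: none
Why: Rhodium-catalysed asymmetric 1,4-addition of an arylboronic acid to a coumarin (Hayashi–Miyaura reaction) should set C1 as 4S under control of the chiral bisphosphine.

Step 3
Reactants: 4 (4S)-4-aryl dihydrocoumarin; 5 tert-butyl bromoacetate
Product: 6 tert-butyl 2-[(3R,4S)-8-[(tert-butyldimethylsilyl)oxy]-7-methoxy-2-oxo-4-(3,4,5-trimethoxyphenyl)-3,4-dihydro-2H-chromen-3-yl]acetate
Conditions: LiN(SiMe3)2, THF, −78 °C; then 5, −78 to −40 °C
Reagents that add atoms: none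
Why: In this lactone enolate alkylation the electrophile should enter anti to the pseudoaxial C4 aryl group, giving the 3,4-trans lactone, which equals the 1,2-cis relation of the tetralin because the lactone carbonyl becomes the exocyclic carbon C2a.

Step 4
Reactants: 6 trans-alkylated lactone
Product: 7 tert-butyl (3R,4S)-4-{3-[(tert-butyldimethylsilyl)oxy]-2-hydroxy-4-methoxyphenyl}-3-(hydroxymethyl)-4-(3,4,5-trimethoxyphenyl)butanoate
Conditions: LiBH4, THF, 0 °C
Reagents that add atoms: none
Why: Chemoselective hydride reduction should open the activated aryl lactone to the C8 phenol and the C2a alcohol much faster than it touches the hindered tert-butyl ester, which also resists relactonisation, and C2 is no longer epimerisable afterwards.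

Step 5
Reactants: 7 phenol alcohol
Product: 8 tert-butyl (3R,4S)-4-{2,3-bis[(tert-butyldimethylsilyl)oxy]-4-methoxyphenyl}-3-{[(tert-butyldimethylsilyl)oxy]methyl}-4-(3,4,5-trimethoxyphenyl)butanoate
Conditions: TBSCl (3 equiv), imidazole, DMAP (cat.), DMF, 40 °C
Reagents that add atoms: tert-butyldimethylsilyl chloride (TBSCl), C[Si](C)(Cl)C(C)(C)C
Why: Silylation of the phenol and the primary alcohol prevents lactonisation and ring aminomethylation in the next step; a silyl shift between the two catechol oxygens would be without consequence since both end up silylated.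

Step 6
Reactants: 8 tris-silyl ether ester
Product: 11 tert-butyl (3S,4S)-4-{2,3-bis[(tert-butyldimethylsilyl)oxy]-4-methoxyphenyl}-3-{[(tert-butyldimethylsilyl)oxy]methyl}-2-methylidene-4-(3,4,5-trimethoxyphenyl)butanoate, via Mannich base 9 (not isolated), via methiodide 10 (not isolated)
Conditions: LiN(iPr)2, THF, −78 °C; CH2=NMe2 I (Eschenmoser's salt), −78 to 0 °C; MeI, CH2Cl2, 25 °C; DBU, CH2Cl2, 25 °C
Reagents that add atoms: dimethyl(methylidene)ammonium iodide (Eschenmoser's salt), C[N+](C)=C.[I-]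
Why: A Mannich reaction at the only enolisable position (the CH2 next to the ester), followed by quaternisation and Hofmann-type elimination, should give the acrylate whose CH2 is the future C4 without touching C1 or C2.

Step 7
Reactants: 11 acrylate
Product: 13 tert-butyl (2S,3S,4S)-3-{[(tert-butyldimethylsilyl)oxy]methyl}-5,6-dihydroxy-7-methoxy-4-(3,4,5-trimethoxyphenyl)-1,2,3,4-tetrahydronaphthalene-2-carboxylate, via catechol acrylate 12 (not isolated)
Conditions: Bu4NF (2.2 equiv), THF, 0 °C; then KOtBu (4 equiv), tBuOH, argon, 25 to 60 °C; aq NH4Cl work-up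
Reagents that add atoms: none
Why: Fluoride unmasks the catechol; the C7 phenoxide is a vinylogous enolate whose para carbon C4a adds to the acrylate CH2 (C4), and tautomerisation of the cyclohexadienone back to the phenol makes the C–C bond formation irreversible, whereas attack by the C8 oxygen (seven-membered ether) is a reversible oxa-Michael addition. The closest known reaction type is the intramolecular Friedel–Crafts-type Michael addition (carbon alkylation) of phenolates. Ring B closes in a 6-endo-trig mode, both acrylate carbons ending up in the new ring. The new stereocentre C3 is set under thermodynamic control: tert-butoxide equilibrates the ester α-carbon and the ester should settle equatorial and trans to the C2 silyloxymethyl group, because the cis epimer would place it syn-diaxial to the C1 aryl group, which the peri C8 oxygen holds pseudoaxial. The step needs ring A to react instead of the more electron-rich trimethoxyphenyl ring, and at C4a only; the phenoxide, present on ring A alone, and the para relation of the C7 oxygen to C4a within reach of the tether secure both. C1 and C2 carry no acidic hydrogen under these conditions and should not be scrambled.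

Step 8
Reactants: 13 tetralin ester
Product: 15 (6S,7S,8S)-6,7-bis(hydroxymethyl)-3-methoxy-8-(3,4,5-trimethoxyphenyl)-5,6,7,8-tetrahydronaphthalene-1,2-diol, via monosilyl ether 14 (not isolated)
Conditions: LiAlH4, THF, 0 to 50 °C; then HCl, MeOH, 25 °C
Reagents that add atoms: none
Why: Hydride reduction of the tert-butyl ester should give the C3 hydroxymethyl group without touching the three stereocentres, and acidic methanol removes the remaining primary silyl ether.

Compound list
1 | 8-hydroxy-7-methoxycoumarin | COc1ccc2ccc(=O)oc2c1O | starting material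
2 | 8-[(tert-butyldimethylsilyl)oxy]-7-methoxycoumarin | COc1ccc2ccc(=O)oc2c1O[Si](C)(C)C(C)(C)C | intermediate
3 | 3,4,5-trimethoxyphenylboronic acid | COc1cc(B(O)O)cc(OC)c1OC | starting material
4 | (4S)-8-[(tert-butyldimethylsilyl)oxy]-7-methoxy-4-(3,4,5-trimethoxyphenyl)-3,4-dihydro-2H-chromen-2-one | COc1ccc2c(c1O[Si](C)(C)C(C)(C)C)OC(=O)C[C@H]2c1cc(OC)c(OC)c(OC)c1 | intermediate
5 | tert-butyl bromoacetate | CC(C)(C)OC(=O)CBr | starting material
6 | tert-butyl 2-[(3R,4S)-8-[(tert-butyldimethylsilyl)oxy]-7-methoxy-2-oxo-4-(3,4,5-trimethoxyphenyl)-3,4-dihydro-2H-chromen-3-yl]acetate (3,4-trans) | COc1ccc2c(c1O[Si](C)(C)C(C)(C)C)OC(=O)[C@H](CC(=O)OC(C)(C)C)[C@H]2c1cc(OC)c(OC)c(OC)c1 | intermediate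
7 | tert-butyl (3R,4S)-4-{3-[(tert-butyldimethylsilyl)oxy]-2-hydroxy-4-methoxyphenyl}-3-(hydroxymethyl)-4-(3,4,5-trimethoxyphenyl)butanoate | COc1ccc([C@H](c2cc(OC)c(OC)c(OC)c2)[C@H](CO)CC(=O)OC(C)(C)C)c(O)c1O[Si](C)(C)C(C)(C)C | intermediate
8 | tert-butyl (3R,4S)-4-{2,3-bis[(tert-butyldimethylsilyl)oxy]-4-methoxyphenyl}-3-{[(tert-butyldimethylsilyl)oxy]methyl}-4-(3,4,5-trimethoxyphenyl)butanoate | COc1ccc([C@H](c2cc(OC)c(OC)c(OC)c2)[C@H](CO[Si](C)(C)C(C)(C)C)CC(=O)OC(C)(C)C)c(O[Si](C)(C)C(C)(C)C)c1O[Si](C)(C)C(C)(C)C | intermediate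
9 | Mannich base: tert-butyl (2RS,3S,4S)-2-[(dimethylamino)methyl] derivative of 8 (epimers at the ester α-carbon) | COc1ccc([C@H](c2cc(OC)c(OC)c(OC)c2)[C@H](CO[Si](C)(C)C(C)(C)C)C(CN(C)C)C(=O)OC(C)(C)C)c(O[Si](C)(C)C(C)(C)C)c1O[Si](C)(C)C(C)(C)C | intermediate
10 | methiodide of 9 (trimethylammonium iodide) | COc1ccc([C@H](c2cc(OC)c(OC)c(OC)c2)[C@H](CO[Si](C)(C)C(C)(C)C)C(C[N+](C)(C)C)C(=O)OC(C)(C)C)c(O[Si](C)(C)C(C)(C)C)c1O[Si](C)(C)C(C)(C)C.[I-] | intermediate
11 | tert-butyl (3S,4S)-4-{2,3-bis[(tert-butyldimethylsilyl)oxy]-4-methoxyphenyl}-3-{[(tert-butyldimethylsilyl)oxy]methyl}-2-methylidene-4-(3,4,5-trimethoxyphenyl)butanoate | COc1ccc([C@H](c2cc(OC)c(OC)c(OC)c2)[C@H](CO[Si](C)(C)C(C)(C)C)C(=C)C(=O)OC(C)(C)C)c(O[Si](C)(C)C(C)(C)C)c1O[Si](C)(C)C(C)(C)C | intermediate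
12 | tert-butyl (3S,4S)-3-{[(tert-butyldimethylsilyl)oxy]methyl}-4-(2,3-dihydroxy-4-methoxyphenyl)-2-methylidene-4-(3,4,5-trimethoxyphenyl)butanoate (free catechol, present as its phenoxide) | COc1ccc([C@H](c2cc(OC)c(OC)c(OC)c2)[C@H](CO[Si](C)(C)C(C)(C)C)C(=C)C(=O)OC(C)(C)C)c(O)c1O | intermediate
13 | tert-butyl (2S,3S,4S)-3-{[(tert-butyldimethylsilyl)oxy]methyl}-5,6-dihydroxy-7-methoxy-4-(3,4,5-trimethoxyphenyl)-1,2,3,4-tetrahydronaphthalene-2-carboxylate (aryl and silyloxymethyl cis, silyloxymethyl and ester trans) | COc1cc2c(c(O)c1O)[C@H](c1cc(OC)c(OC)c(OC)c1)[C@H](CO[Si](C)(C)C(C)(C)C)[C@@H](C(=O)OC(C)(C)C)C2 | intermediate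
14 | (6S,7S,8S)-7-{[(tert-butyldimethylsilyl)oxy]methyl}-6-(hydroxymethyl)-3-methoxy-8-(3,4,5-trimethoxyphenyl)-5,6,7,8-tetrahydronaphthalene-1,2-diol | COc1cc2c(c(O)c1O)[C@H](c1cc(OC)c(OC)c(OC)c1)[C@H](CO[Si](C)(C)C(C)(C)C)[C@@H](CO)C2 | intermediate
15 | (6S,7S,8S)-6,7-bis(hydroxymethyl)-3-methoxy-8-(3,4,5-trimethoxyphenyl)-5,6,7,8-tetrahydronaphthalene-1,2-diol (CNP0188980.2; aryl cis to the neighbouring hydroxymethyl, the two hydroxymethyl groups trans) | COc1cc2c(c(O)c1O)[C@H](c1cc(OC)c(OC)c(OC)c1)[C@H](CO)[C@@H](CO)C2 | target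

Total step count: 8. Longest linear sequence: 8 steps (from 1; compounds 3 and 5 are commercial).

Steps most likely to fail

Step 7 (key ring closure). The phenoxide may react only reversibly through oxygen, the simple ester acceptor may be too weak for carbon attack before the acrylate oligomerises or its double bond migrates, and equilibration at C3 may remain incomplete. The fallback raises the acceptor to the aldehyde level and lets the aldehyde set C3. It sets out from 11: iBu2AlH (CH2Cl2, −78 °C) should give the allylic alcohol F1, and MnO2 (CH2Cl2, 25 °C) the 2-substituted acrolein F2. K2CO3 in MeOH under argon should then cleave the two aryl silyl ethers to the catechol enal F3 (not isolated), whose phenoxide should add through C4a to the much more electrophilic enal. The resulting tetralin aldehyde F4 should epimerise under the same mild base to the equatorial, trans isomer. NaBH4 (MeOH, 0 °C) would reduce F4 to 14, where the fallback comes back to the route for the acidic desilylation of step 8.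

Step 2 (asymmetric arylation). Insertion into the electron-rich, 8-substituted coumarin may be slow, so that protodeboronation of the electron-rich boronic acid outruns it, or facial selectivity may be insufficient. The fallback separates C–C bond formation from the stereo-determining event. It sets out from 2: oxidative Heck arylation with 3 (Pd(OAc)2, 1,10-phenanthroline, O2, DMF, 80 °C) should give the 4-arylcoumarin F5. Copper hydride-catalysed asymmetric conjugate reduction (Cu(OAc)2, the DTBM-SEGPHOS enantiomer that gives 4S, (EtO)2MeSiH, tBuOH, toluene, 25 °C) would then deliver 4, where it comes back to the route.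

Step 6 (α-methylenation). Enolisation of the hindered ester may be incomplete, the aryl silyl ethers may be attacked by the amide base, or quaternisation and elimination may stall. The fallback replaces the Mannich/elimination sequence by aldol addition and dehydration. It sets out from 8: LiN(iPr)2 (THF, −78 °C) followed by monomeric formaldehyde should give the β-hydroxy ester F6. MsCl and Et3N (CH2Cl2, 0 °C) would convert it to the mesylate F7, and DBU (CH2Cl2, 25 °C) should eliminate it to 11, where it comes back to the route.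

Further compounds
F1 | step 7 | (3S,4S)-4-{2,3-bis[(tert-butyldimethylsilyl)oxy]-4-methoxyphenyl}-3-{[(tert-butyldimethylsilyl)oxy]methyl}-2-methylidene-4-(3,4,5-trimethoxyphenyl)butan-1-ol | COc1ccc([C@H](c2cc(OC)c(OC)c(OC)c2)[C@H](CO[Si](C)(C)C(C)(C)C)C(=C)CO)c(O[Si](C)(C)C(C)(C)C)c1O[Si](C)(C)C(C)(C)C
F2 | step 7 | (3S,4S)-4-{2,3-bis[(tert-butyldimethylsilyl)oxy]-4-methoxyphenyl}-3-{[(tert-butyldimethylsilyl)oxy]methyl}-2-methylidene-4-(3,4,5-trimethoxyphenyl)butanal | COc1ccc([C@H](c2cc(OC)c(OC)c(OC)c2)[C@H](CO[Si](C)(C)C(C)(C)C)C(=C)C=O)c(O[Si](C)(C)C(C)(C)C)c1O[Si](C)(C)C(C)(C)C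
F3 | step 7 | (3S,4S)-3-{[(tert-butyldimethylsilyl)oxy]methyl}-4-(2,3-dihydroxy-4-methoxyphenyl)-2-methylidene-4-(3,4,5-trimethoxyphenyl)butanal | COc1ccc([C@H](c2cc(OC)c(OC)c(OC)c2)[C@H](CO[Si](C)(C)C(C)(C)C)C(=C)C=O)c(O)c1O
F4 | step 7 | (2S,3S,4S)-3-{[(tert-butyldimethylsilyl)oxy]methyl}-5,6-dihydroxy-7-methoxy-4-(3,4,5-trimethoxyphenyl)-1,2,3,4-tetrahydronaphthalene-2-carbaldehyde | COc1cc2c(c(O)c1O)[C@H](c1cc(OC)c(OC)c(OC)c1)[C@H](CO[Si](C)(C)C(C)(C)C)[C@@H](C=O)C2
F5 | step 2 | 8-[(tert-butyldimethylsilyl)oxy]-7-methoxy-4-(3,4,5-trimethoxyphenyl)-2H-chromen-2-one | COc1ccc2c(-c3cc(OC)c(OC)c(OC)c3)cc(=O)oc2c1O[Si](C)(C)C(C)(C)C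
F6 | step 6 | tert-butyl (2RS,3S,4S)-4-{2,3-bis[(tert-butyldimethylsilyl)oxy]-4-methoxyphenyl}-3-{[(tert-butyldimethylsilyl)oxy]methyl}-2-(hydroxymethyl)-4-(3,4,5-trimethoxyphenyl)butanoate | COc1ccc([C@H](c2cc(OC)c(OC)c(OC)c2)[C@H](CO[Si](C)(C)C(C)(C)C)C(CO)C(=O)OC(C)(C)C)c(O[Si](C)(C)C(C)(C)C)c1O[Si](C)(C)C(C)(C)C
F7 | step 6 | tert-butyl (2RS,3S,4S)-4-{2,3-bis[(tert-butyldimethylsilyl)oxy]-4-methoxyphenyl}-3-{[(tert-butyldimethylsilyl)oxy]methyl}-2-{[(methanesulfonyl)oxy]methyl}-4-(3,4,5-trimethoxyphenyl)butanoate | COc1ccc([C@H](c2cc(OC)c(OC)c(OC)c2)[C@H](CO[Si](C)(C)C(C)(C)C)C(COS(C)(=O)=O)C(=O)OC(C)(C)C)c(O[Si](C)(C)C(C)(C)C)c1O[Si](C)(C)C(C)(C)C
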